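**Retrosynthetic overview**

1. The target is the mono-O-prenyl ether of C2-symmetric (−)-pinoresinol, so the last disconnection is the aryl O–prenyl bond (either phenol gives the same compound).
2. (−)-Pinoresinol is opened at both benzylic C7–O bonds to (+)-(8S,8′S)-secoisolariciresinol; forward, one double dehydrogenative cycloetherification forms both C–O bonds and sets C7 and C7′.
3. The 8S,8′S pair and the C8–C8′ bond come from an auxiliary-controlled oxidative enolate homocoupling of an N-(3-arylpropanoyl)oxazolidinone, followed by global hydride reduction.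
4. The coupling substrate is made in one pot from dihydroferulic acid, pivaloyl chloride and (R)-4-isopropyloxazolidin-2-one.
5. Ring order: no ring until the key step; then oxolane ring A (C7–O–C9′) and oxolane ring B (C7′–O–C9) close in the same flask to the cis-fused furofuran.

Assumption: the SMILES is read as the 4-O-prenyl ether of (−)-pinoresinol, 7R,8S,7′R,8′S in lignan numbering (C7 benzylic, C8 methine, C9 CH2O, primes for the second half), which is (1R,3aS,4R,6aS) in furofuran numbering; dihydroferulic acid, pivaloyl chloride, (R)-4-isopropyl-1,3-oxazolidin-2-one, DDQ and prenyl bromide are taken as catalogue chemicals.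

**Route**

Step 1
Reactants: 1 3-(4-hydroxy-3-methoxyphenyl)propanoic acid (dihydroferulic acid); 2 pivaloyl chloride; 3 (R)-4-isopropyl-1,3-oxazolidin-2-one
Product: 5 (4R)-3-[3-(3-methoxy-4-pivaloyloxyphenyl)propanoyl]-4-isopropyl-1,3-oxazolidin-2-one, via mixed pivalic anhydride 4 (not isolated)
Conditions: 2 (2.2 equiv), Et3N (3.5 equiv), DMAP (5 mol%), THF, −20 to 0 °C; then LiCl (1.2 equiv), 3 (1.1 equiv), rt
Reagents that add atoms: pivaloyl chloride CC(C)(C)C(=O)Cl; (R)-4-isopropyl-1,3-oxazolidin-2-one CC(C)[C@@H]1COC(=O)N1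
Why: An acid chloride acylates far faster than a mixed anhydride, so with excess 2 the carboxylate gives the mixed pivalic anhydride and the phenol its hindered pivalate, after which the LiCl-activated oxazolidinone attacks only the unhindered acyl carbon of 4 (mixed-anhydride N-acylation of an Evans auxiliary); no stereocentre is formed.

Step 2
Reactants: 5 (two molecules)
Product: 8 (2S,3S)-2,3-bis[(3-methoxy-4-pivaloyloxyphenyl)methyl]-1,4-bis[(4R)-4-isopropyl-2-oxo-1,3-oxazolidin-3-yl]butane-1,4-dione, via lithium Z-enolate 6 (not isolated), via trichlorotitanium Z-enolate 7 (not isolated)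
Conditions: LiN(iPr)2 (1.1 equiv), THF, −78 °C, 30 min; then TiCl4 (1.1 equiv), −78 °C to rt
Reagents that add atoms: none
Why: Oxidative enolate homocoupling: the chelated Z-enolate 6 is transmetallated to the tetravalent titanium enolate 7, electron transfer to titanium (leaving trivalent titanium) gives a chelated α-carbonyl radical, and the C8–C8′ bond forms on the face opposite the isopropyl group of each (4R)-auxiliary, giving the like 2S,3S dimer (the mirror image of the 2R,3R outcome known for (4S)-auxiliaries on 3-arylpropanoyl imides), while the hindered aryl pivalates are inert to the amide base at −78 °C.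

Step 3
Reactants: 8
Product: 9 (+)-secoisolariciresinol [(2S,3S)-2,3-bis[(4-hydroxy-3-methoxyphenyl)methyl]butane-1,4-diol]
Conditions: LiAlH4 (5 equiv), THF, 0 °C to rt; then aqueous potassium sodium tartrate
Reagents that add atoms: none
Why: Hydride reduction (reductive removal of the Evans auxiliary): LiAlH4 reduces both exocyclic imide carbonyls to primary alcohols, releasing 3, and cleaves both aryl pivalates in the same operation, without enolising C8 or C8′, so 2S,3S is retained.

Step 4
Reactants: 9
Product: 13 (−)-pinoresinol [4,4′-[(1R,3aS,4R,6aS)-tetrahydro-1H,3H-furo[3,4-c]furan-1,4-diyl]bis(2-methoxyphenol)], via seco p-quinone methide 10 (not isolated), via (−)-lariciresinol 11 (not isolated), via lariciresinol p-quinone methide 12 (not isolated)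
Conditions: DDQ (2.05 equiv, added over 2 h), 4 Å molecular sieves, 1,4-dioxane, 20 °C, dark
Reagents that add atoms: none
Why: Proposed new method: double dehydrogenative cycloetherification, in which DDQ takes hydride from the benzylic C7–H of the 4-alkyl-2-methoxyphenol to give p-quinone methide 10, the C9′ hydroxyl adds intramolecularly (oxa-1,6-addition, five-membered ring) with the aryl group trans to the neighbouring CH2OH to give 11, and a second identical cycle through 12 closes ring B with the aryl group on the convex face, so that C7 and C7′ are both set R by the existing 8S,8′S centres just as in the ring closures of the bis-quinone methide formed on oxidative dimerisation of coniferyl alcohol; slow addition keeps DDQ low so that the benzylic CH2 groups react before the more hindered, concave-face benzylic ether C–H of 11 and 13, and the neutral acid-free medium favours O-capture over Friedel–Crafts closure to an aryltetralin; the closest known reaction type is DDQ dehydrogenation of 4-alkylphenols to p-quinone methides with capture by an alcohol, which stops at the α-alkoxy stage with one equivalent of oxidant.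

Step 5
Reactants: 13 (−)-pinoresinol; 14 1-bromo-3-methylbut-2-ene (prenyl bromide)
Product: 15 4-[(1R,3aS,4R,6aS)-4-[3-methoxy-4-(3-methylbut-2-enyloxy)phenyl]tetrahydro-1H,3H-furo[3,4-c]furan-1-yl]-2-methoxyphenol
Conditions: 14 (0.9 equiv), K2CO3 (1.1 equiv), acetone, rt, 16 h; recovered 13 recycled
Reagents that add atoms: 1-bromo-3-methylbut-2-ene CC(C)=CCBr
Why: Williamson ether synthesis (SN2 at the primary allylic carbon): the two phenols of C2-symmetric 13 are equivalent and remote, so either gives 15 and a slight deficit of 14 limits bis-alkylation (statistical, about 45 % per pass with 13 recovered), and K2CO3 at room temperature does not touch the four stereocentres.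

**Compound list**

1 | 3-(4-hydroxy-3-methoxyphenyl)propanoic acid (dihydroferulic acid) | COc1cc(CCC(=O)O)ccc1O | starting material
2 | pivaloyl chloride (2,2-dimethylpropanoyl chloride) | CC(C)(C)C(=O)Cl | starting material
3 | (R)-4-isopropyl-1,3-oxazolidin-2-one | CC(C)[C@@H]1COC(=O)N1 | starting material
4 | 3-(3-methoxy-4-pivaloyloxyphenyl)propanoic pivalic anhydride (not isolated) | COc1cc(CCC(=O)OC(=O)C(C)(C)C)ccc1OC(=O)C(C)(C)C | intermediate
5 | (4R)-3-[3-(3-methoxy-4-pivaloyloxyphenyl)propanoyl]-4-isopropyl-1,3-oxazolidin-2-one | COc1cc(CCC(=O)N2[C@H](C(C)C)COC2=O)ccc1OC(=O)C(C)(C)C | intermediate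
6 | lithium (Z)-enolate of 5 (not isolated) | [Li+].[O-]/C(=C\Cc1ccc(OC(=O)C(C)(C)C)c(OC)c1)N1[C@H](C(C)C)COC1=O | intermediate
7 | trichlorotitanium (Z)-enolate of 5 (not isolated) | Cl[Ti](Cl)(Cl)O/C(=C\Cc1ccc(OC(=O)C(C)(C)C)c(OC)c1)N1[C@H](C(C)C)COC1=O | intermediate
8 | (2S,3S)-2,3-bis[(3-methoxy-4-pivaloyloxyphenyl)methyl]-1,4-bis[(4R)-4-isopropyl-2-oxo-1,3-oxazolidin-3-yl]butane-1,4-dione | COc1cc(C[C@H](C(=O)N2[C@H](C(C)C)COC2=O)[C@H](Cc2ccc(OC(=O)C(C)(C)C)c(OC)c2)C(=O)N2[C@H](C(C)C)COC2=O)ccc1OC(=O)C(C)(C)C | intermediate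
9 | (+)-secoisolariciresinol, (2S,3S)-2,3-bis[(4-hydroxy-3-methoxyphenyl)methyl]butane-1,4-diol | COc1cc(C[C@H](CO)[C@H](Cc2ccc(O)c(OC)c2)CO)ccc1O | intermediate
10 | p-quinone methide of 9 at C7, 4-[(2S,3S)-4-hydroxy-3-[(4-hydroxy-3-methoxyphenyl)methyl]-2-(hydroxymethyl)butylidene]-2-methoxycyclohexa-2,5-dien-1-one (not isolated) | COC1=CC(=C[C@H](CO)[C@H](Cc2ccc(O)c(OC)c2)CO)C=CC1=O | intermediate
11 | (−)-lariciresinol, [(2R,3S,4S)-2-(4-hydroxy-3-methoxyphenyl)-4-[(4-hydroxy-3-methoxyphenyl)methyl]oxolan-3-yl]methanol (not isolated) | COc1cc([C@@H]2OC[C@@H](Cc3ccc(O)c(OC)c3)[C@H]2CO)ccc1O | intermediate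
12 | p-quinone methide of 11 at C7′ (exocyclic C7′=C1′ on the dienone ring; 7R,8S,8′S retained; not isolated) | COc1cc([C@@H]2OC[C@@H](C=C3C=CC(=O)C(OC)=C3)[C@H]2CO)ccc1O | intermediate
13 | (−)-pinoresinol, 4,4′-[(1R,3aS,4R,6aS)-tetrahydro-1H,3H-furo[3,4-c]furan-1,4-diyl]bis(2-methoxyphenol) | COc1cc([C@@H]2OC[C@@H]3[C@H]2CO[C@H]3c2ccc(O)c(OC)c2)ccc1O | intermediate
14 | 1-bromo-3-methylbut-2-ene (prenyl bromide) | CC(C)=CCBr | starting material
15 | 4-[(1R,3aS,4R,6aS)-4-[3-methoxy-4-(3-methylbut-2-enyloxy)phenyl]tetrahydro-1H,3H-furo[3,4-c]furan-1-yl]-2-methoxyphenol | COc1cc([C@@H]2OC[C@@H]3[C@H]2CO[C@H]3c2ccc(OCC=C(C)C)c(OC)c2)ccc1O | target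

**Step count and risks**

Total steps: 5. Longest linear sequence: 5 (fully linear).

Step 4 (the proposed new step) is the most likely to fail. The benzylic ether C–H of 11 and 13 is electronically activated, so DDQ may over-oxidise the product or the intermediate 11; an aryltetralin may also form if the medium turns acidic. The fallback uses known chemistry, sets out from 9 and comes back at 13. Peracetylation of 9 (Ac2O, pyridine) gives (2S,3S)-2,3-bis[(4-acetoxy-3-methoxyphenyl)methyl]butane-1,4-diyl diacetate F8. Wohl–Ziegler bromination (NBS, catalytic AIBN, PhCF3, 80 °C) of the two benzylic CH2 groups gives (2S,3S)-2,3-bis[(4-acetoxy-3-methoxyphenyl)bromomethyl]butane-1,4-diyl diacetate F9. Solvolysis of the benzylic bromides (NaHCO3, aqueous acetone) and removal of the four acetates (K2CO3, MeOH) gives (2S,3S)-1,4-bis(4-hydroxy-3-methoxyphenyl)-2,3-bis(hydroxymethyl)butane-1,4-diol F10. The established acid cyclodehydration of this tetraol (0.1 M HCl in aqueous THF, through the p-hydroxybenzyl cations) then gives 13.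

Step 2 is the second risk: radical enolate couplings give moderate yields, the unlike (meso-type) dimer has to be separated, and the aryl pivalates are a new substituent for this coupling. The fallback replaces the dimerisation by two stepwise enolate alkylations (the classical dibenzylbutyrolactone route); it sets out from 5 and comes back at 9. Evans alkylation of 5 (NaN(SiMe3)2, THF, −78 °C; tert-butyl bromoacetate) gives tert-butyl (3S)-3-[(3-methoxy-4-pivaloyloxyphenyl)methyl]-4-[(4R)-4-isopropyl-2-oxo-1,3-oxazolidin-3-yl]-4-oxobutanoate F2. Reductive removal of the auxiliary (LiBH4, MeOH, THF, 0 °C) gives tert-butyl (3S)-4-hydroxy-3-[(3-methoxy-4-pivaloyloxyphenyl)methyl]butanoate F3, which lactonises with TFA in CH2Cl2 to (4S)-4-[(3-methoxy-4-pivaloyloxyphenyl)methyl]oxolan-2-one F4. Commercial 4-(benzyloxy)-3-methoxybenzyl alcohol and PBr3 give 4-(benzyloxy)-3-methoxybenzyl bromide F5. Alkylation of the lithium enolate of F4 (LiN(SiMe3)2, THF, −78 °C) with F5 occurs trans to the existing benzyl group and gives (3S,4S)-3-[(4-benzyloxy-3-methoxyphenyl)methyl]-4-[(3-methoxy-4-pivaloyloxyphenyl)methyl]oxolan-2-one F6. LiAlH4 opens the lactone and removes the pivalate to give (2S,3S)-2-[(4-benzyloxy-3-methoxyphenyl)methyl]-3-[(4-hydroxy-3-methoxyphenyl)methyl]butane-1,4-diol F7, and hydrogenolysis (H2, palladium on carbon, EtOAc) gives 9.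

Step 1 is the third risk: in the one-pot double acylation the free phenol of one molecule may attack the mixed anhydride of another and give aryl ester oligomers. The fallback separates the two acylations; it sets out from 1 and comes back at 5. The phenol is acylated first as its phenoxide under Schotten–Baumann conditions (2, aqueous NaOH, 0 °C; any mixed anhydride at the carboxylate hydrolyses back) to give 3-(3-methoxy-4-pivaloyloxyphenyl)propanoic acid F1. After isolation, F1 is loaded onto 3 by the standard sequence (2, Et3N, THF, −20 °C; then LiCl and 3) through 4 to give 5.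

**Further compounds**

F1 | step 1 | 3-(3-methoxy-4-pivaloyloxyphenyl)propanoic acid | COc1cc(CCC(=O)O)ccc1OC(=O)C(C)(C)C
F2 | step 2 | tert-butyl (3S)-3-[(3-methoxy-4-pivaloyloxyphenyl)methyl]-4-[(4R)-4-isopropyl-2-oxo-1,3-oxazolidin-3-yl]-4-oxobutanoate | COc1cc(C[C@@H](CC(=O)OC(C)(C)C)C(=O)N2[C@H](C(C)C)COC2=O)ccc1OC(=O)C(C)(C)C
F3 | step 2 | tert-butyl (3S)-4-hydroxy-3-[(3-methoxy-4-pivaloyloxyphenyl)methyl]butanoate | COc1cc(C[C@H](CO)CC(=O)OC(C)(C)C)ccc1OC(=O)C(C)(C)C
F4 | step 2 | (4S)-4-[(3-methoxy-4-pivaloyloxyphenyl)methyl]oxolan-2-one | COc1cc(C[C@@H]2COC(=O)C2)ccc1OC(=O)C(C)(C)C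
F5 | step 2 | 4-(benzyloxy)-3-methoxybenzyl bromide | COc1cc(CBr)ccc1OCc1ccccc1
F6 | step 2 | (3S,4S)-3-[(4-benzyloxy-3-methoxyphenyl)methyl]-4-[(3-methoxy-4-pivaloyloxyphenyl)methyl]oxolan-2-one | COc1cc(C[C@@H]2COC(=O)[C@H]2Cc2ccc(OCc3ccccc3)c(OC)c2)ccc1OC(=O)C(C)(C)C
F7 | step 2 | (2S,3S)-2-[(4-benzyloxy-3-methoxyphenyl)methyl]-3-[(4-hydroxy-3-methoxyphenyl)methyl]butane-1,4-diol | COc1cc(C[C@H](CO)[C@H](Cc2ccc(OCc3ccccc3)c(OC)c2)CO)ccc1O
F8 | step 4 | (2S,3S)-2,3-bis[(4-acetoxy-3-methoxyphenyl)methyl]butane-1,4-diyl diacetate | COc1cc(C[C@H](COC(C)=O)[C@H](Cc2ccc(OC(C)=O)c(OC)c2)COC(C)=O)ccc1OC(C)=O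
F9 | step 4 | (2S,3S)-2,3-bis[(4-acetoxy-3-methoxyphenyl)bromomethyl]butane-1,4-diyl diacetate (epimers at the CHBr carbons) | COc1cc(C(Br)[C@H](COC(C)=O)[C@H](C(Br)c2ccc(OC(C)=O)c(OC)c2)COC(C)=O)ccc1OC(C)=O
F10 | step 4 | (2S,3S)-1,4-bis(4-hydroxy-3-methoxyphenyl)-2,3-bis(hydroxymethyl)butane-1,4-diol (epimers at C1 and C4) | COc1cc(C(O)[C@H](CO)[C@H](C(O)c2ccc(O)c(OC)c2)CO)ccc1O
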